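**Retrosynthetic overview**

1. The target is reached by deoxygenation at pinane C3 of spiro ketone 21; the C3 oxygen is a temporary group left behind by the key step.
2. 21 comes from hemiketal 19 by ionisation to a cyclic oxocarbenium ion and a semipinacol shift of the bridgehead of a bicyclo[2.1.1]hexan-2-ol. The five-membered ring C1–C3–C4–C5–C7 takes the oxocarbenium carbon in between C1 and C3 and becomes the six-membered ring C1–C2–C3–C4–C5–C7, so the pinane skeleton and the spiro centre arise together.
3. Enabling feature: the spiro carbon C2 of that six-membered carbocycle carries the pyran oxygen O1' (so it can be the carbenium terminus of a 1,2-shift) and lies next to bridgehead C1 (the migrating atom). Its ring neighbour C3 is a plain CH2 that can pass through the carbinol and ketone levels.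
4. 19 comes from a Cu(OTf)2/bis(oxazoline)-catalysed Michael addition (sets C4') of syncarpic acid 17 to α'-hydroxy enone 14. 14 comes from (1R,4R)-5,5-dimethylbicyclo[2.1.1]hexan-2-one 9 by methoxyallene addition and cross-metathesis; 9 comes from the crossed [2+2] photocycloaddition of dienone 5 followed by sulfoximine resolution.
5. Ring order: cyclobutane and five-membered carbocycle together (photocycloaddition), then the dihydropyran (hemiketal), then the six-membered carbocycle by ring expansion. The syncarpic ring is made from an acylphloroglucinol by dearomatising methylation.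

Key step: step 11

Remark: 6 is racemic and 19 is an anomeric mixture in equilibrium with 18, so their SMILES carry no descriptor at the centres concerned. Unprimed numbers are pinane positions (C1–C7), primed numbers are chromene positions, and isobutyl means 2-methylpropyl.

**Route**

Step 1
Reactants: 1 4-methylpent-3-enoic acid
Product: 3 N-methoxy-N,4-dimethylpent-3-enamide, via acyl imidazolide 2 (not isolated)
Conditions: 1,1'-carbonyldiimidazole, CH2Cl2, 0 °C → rt; then MeNH(OMe)·HCl, rt
Reagents that add atoms: N,O-dimethylhydroxylamine hydrochloride, CNOC.Cl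
Why: Carbonyldiimidazole activation and aminolysis (Weinreb amide formation) run under near-neutral conditions that should leave the β,γ-double bond out of conjugation.

Step 2
Reactants: 3 N-methoxy-N,4-dimethylpent-3-enamide; 4 vinylmagnesium bromide
Product: 5 6-methylhepta-1,5-dien-3-one
Conditions: CH2=CHMgBr, THF, −20 → 0 °C; inverse quench into cold 1 M HCl
Reagents that add atoms: none
Why: Weinreb ketone synthesis, in which the chelated tetrahedral adduct prevents over-addition and the acidic inverse quench removes the liberated amine before it can add to the vinyl ketone.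

Step 3
Reactants: 5 6-methylhepta-1,5-dien-3-one
Product: 6 rac-5,5-dimethylbicyclo[2.1.1]hexan-2-one
Conditions: hν (350 nm), degassed MeCN, 0.01 M, rt
Reagents that add atoms: none
Why: Intramolecular crossed [2+2] enone–alkene photocycloaddition of a 1,5-hexadien-3-one, in which initial 1,5-closure (rule of five) gives the tertiary radical that collapses onto the α-keto radical; both bridgehead centres form here as the racemate.

Step 4
Reactants: 6 rac-5,5-dimethylbicyclo[2.1.1]hexan-2-one; 7 (S)-N,S-dimethyl-S-phenylsulfoximine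
Product: 8 (S)-S-{[(1R,2R,4R)-2-hydroxy-5,5-dimethylbicyclo[2.1.1]hexan-2-yl]methyl}-N-methyl-S-phenylsulfoximine
Conditions: 7, n-BuLi, THF, −78 °C; then 6; H2O; separation of the two diastereomeric adducts on silica gel
Reagents that add atoms: none
Why: Sulfoximine resolution of a ketone, in which the enantiopure lithiated sulfoximine adds anti to the gem-dimethyl bridge of each enantiomer to give two separable diastereomeric β-hydroxysulfoximines; the one from the (1R,4R)-ketone is kept, to be assigned against the sulfur centre by X-ray analysis.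

Step 5
Reactants: 8 (S)-S-{[(1R,2R,4R)-2-hydroxy-5,5-dimethylbicyclo[2.1.1]hexan-2-yl]methyl}-N-methyl-S-phenylsulfoximine
Product: 9 (1R,4R)-5,5-dimethylbicyclo[2.1.1]hexan-2-one
Conditions: toluene, 110 °C, sealed tube; ketone distilled from the sulfoximine
Reagents that add atoms: none
Why: Thermal retro-addition of the β-hydroxysulfoximine (second half of the sulfoximine resolution) should return the enantiopure ketone without touching its bridgehead centres.

Step 6
Reactants: 9 (1R,4R)-5,5-dimethylbicyclo[2.1.1]hexan-2-one; 10 methoxyallene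
Product: 12 1-[(1R,2R,4R)-2-hydroxy-5,5-dimethylbicyclo[2.1.1]hexan-2-yl]prop-2-en-1-one, via allenyl carbinol 11 (not isolated)
Conditions: 10, n-BuLi, THF, −40 °C; then 9, −78 °C; H2O; then 5% aq. H2SO4, THF, 0 °C
Reagents that add atoms: water, O
Why: 1-Lithio-1-methoxyallene acts as an acryloyl anion equivalent and should add anti to the gem-dimethyl bridge (hydroxyl syn to that bridge, which sets the carbinol centre), and aqueous acid should hydrolyse the allenyl ether to the α'-hydroxy vinyl ketone because water traps the oxocarbenium ion faster than any shift.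

Step 7
Reactants: 12 1-[(1R,2R,4R)-2-hydroxy-5,5-dimethylbicyclo[2.1.1]hexan-2-yl]prop-2-en-1-one; 13 4-methylpent-1-ene
Product: 14 (E)-1-[(1R,2R,4R)-2-hydroxy-5,5-dimethylbicyclo[2.1.1]hexan-2-yl]-5-methylhex-2-en-1-one
Conditions: 13 (5 equiv), second-generation Hoveyda–Grubbs catalyst RuCl2(H2IMes)(=CH-C6H4-2-OiPr) (3 mol%), CH2Cl2, 40 °C
Reagents that add atoms: none
Why: Olefin cross-metathesis of a vinyl ketone with an excess of a terminal alkene should give the (E)-enone under thermodynamic control and tolerates the tertiary alcohol.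

Step 8
Reactants: 15 2',4',6'-trihydroxyacetophenone
Product: 16 2-acetyl-3-hydroxy-4,4,6,6-tetramethylcyclohex-2-ene-1,5-dione
Conditions: NaOMe, MeI, MeOH, 0 °C → reflux
Reagents that add atoms: iodomethane, CI
Why: Exhaustive dearomatising C-methylation of the acylphloroglucinol anion should stop at the tetramethyl stage because the acetyl-bearing carbon is blocked.

Step 9
Reactants: 16 2-acetyl-3-hydroxy-4,4,6,6-tetramethylcyclohex-2-ene-1,5-dione
Product: 17 syncarpic acid (5-hydroxy-2,2,6,6-tetramethylcyclohex-4-ene-1,3-dione)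
Conditions: 6 M aq. HCl, reflux
Reagents that add atoms: none
Why: Acid-mediated retro-Claisen deacetylation of the β-triketone gives syncarpic acid.

Step 10
Reactants: 14 (E)-1-[(1R,2R,4R)-2-hydroxy-5,5-dimethylbicyclo[2.1.1]hexan-2-yl]-5-methylhex-2-en-1-one; 17 syncarpic acid
Product: 19 (4R)-2-hydroxy-2-[(1R,2R,4R)-2-hydroxy-5,5-dimethylbicyclo[2.1.1]hexan-2-yl]-4-isobutyl-6,6,8,8-tetramethyl-3,4-dihydro-2H-chromene-5,7(6H,8H)-dione, via open-chain Michael adduct 18 (not isolated)
Conditions: Cu(OTf)2 (10 mol%), (R,R)-t-Bu-BOX (11 mol%), 4 Å MS, CH2Cl2, 0 °C → rt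
Reagents that add atoms: none
Why: Michael addition of the enolised cyclic 1,3-dione to the enone held as a five-membered chelate (ketone and hydroxyl oxygens) on the bis(oxazoline) complex of divalent copper, a known activation mode for α'-hydroxy enones; in the square-planar chelate the tert-butyl group of the (R,R)-ligand should shield one face of the β-carbon so that the (R)-centre forms, this ligand enantiomer also keeps the bridgehead side of the carbinol away from the oxazoline substituent, and the adduct closes to the hemiketal.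

Step 11
Reactants: 19 (4R)-2-hydroxy-2-[(1R,2R,4R)-2-hydroxy-5,5-dimethylbicyclo[2.1.1]hexan-2-yl]-4-isobutyl-6,6,8,8-tetramethyl-3,4-dihydro-2H-chromene-5,7(6H,8H)-dione
Product: 21 (1R,2R,4'R,5R)-4'-isobutyl-6,6,6',6',8',8'-hexamethyl-3',4'-dihydrospiro[bicyclo[3.1.1]heptane-2,2'-chromene]-3,5',7'(6'H,8'H)-trione, via oxocarbenium ion 20 (not isolated)
Conditions: Tf2NH (10 mol%), anhydrous MgSO4, CH2Cl2, −20 °C → rt
Reagents that add atoms: none
Why: Proposed new method: the acid ionises the hemiketal to the cyclic oxocarbenium ion 20, and the bridgehead carbon of the bicyclo[2.1.1]hexanol, whose bond to the carbinol carbon lies parallel to the empty p orbital, shifts suprafacially (retention at the bridgehead) to the carbenium carbon while the carbinol becomes the C3 ketone (semipinacol 1,2-shift). The closest known reaction type is the acid-promoted pinacol-type ring expansion of cycloalkanols that carry a cyclic enol ether on the carbinol carbon to α-oxaspiro ketones, together with the Prins–pinacol ring enlargement; new are the vinylogous-acyl oxocarbenium terminus and the bridgehead migration that turns a bicyclo[2.1.1]hexane into a bicyclo[3.1.1]heptane. The pyran ring is closed, or held closed, by 6-exo-trig addition of the enol oxygen to the side-chain ketone, while the carbocycle is not closed but grows from five to six members by insertion of the carbenium carbon between bridgehead C1 and C3. The spiro centre is controlled by the carbinol centre: in the favoured rotamer the ring CH2 of the bicycle eclipses the oxocarbenium oxygen and the hydroxyl points to the pyran CH2 (smallest group in the crowded sector, C–O dipoles opposed), so the bridgehead should add to the face that puts the ether oxygen anti to the gem-dimethyl bridge and itself cis to the isobutyl group, as in the target, with C4' and both bridgeheads untouched. The step needs bridgehead rather than methylene migration, which the higher migratory aptitude of the secondary cyclobutyl carbon should secure, and it needs the cyclic oxocarbenium ion rather than the open protonated ketone (α-ketol pathway, opposite facial sense) as terminus, which the preference of such 1,5-dicarbonyl adducts for the cyclic form, the drying agent and a non-chelating acid should secure. Ketone formation and some relief of strain drive the shift, and the new α-keto group shields the tertiary spiro C–O bond from acid ionisation.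

Step 12
Reactants: 21 (1R,2R,4'R,5R)-4'-isobutyl-6,6,6',6',8',8'-hexamethyl-3',4'-dihydrospiro[bicyclo[3.1.1]heptane-2,2'-chromene]-3,5',7'(6'H,8'H)-trione
Product: 22 (1R,2R,3R,4'R,5R)-3-hydroxy-4'-isobutyl-6,6,6',6',8',8'-hexamethyl-3',4'-dihydrospiro[bicyclo[3.1.1]heptane-2,2'-chromene]-5',7'(6'H,8'H)-dione
Conditions: NaBH4, MeOH–CH2Cl2, −40 → 0 °C
Reagents that add atoms: none
Why: Borohydride reduction should be chemoselective for the α-alkoxy ketone over the vinylogous ester and over the ketone flanked by two quaternary carbons; hydride should enter anti to the gem-dimethyl bridge, and the new carbinol centre (either epimer would serve) is removed two steps later.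

Step 13
Reactants: 22 (1R,2R,3R,4'R,5R)-3-hydroxy-4'-isobutyl-6,6,6',6',8',8'-hexamethyl-3',4'-dihydrospiro[bicyclo[3.1.1]heptane-2,2'-chromene]-5',7'(6'H,8'H)-dione
Product: 23 O-[(1R,2R,3R,4'R,5R)-4'-isobutyl-6,6,6',6',8',8'-hexamethyl-5',7'-dioxo-3',4',5',6',7',8'-hexahydrospiro[bicyclo[3.1.1]heptane-2,2'-chromen]-3-yl] S-methyl dithiocarbonate
Conditions: NaH, CS2, THF, 0 °C → rt; then MeI
Reagents that add atoms: carbon disulfide, S=C=S; iodomethane, CI
Why: Xanthate formation (first half of the Barton–McCombie deoxygenation) uses small reagents that reach the hindered secondary alkoxide, and the molecule has no readily enolisable position for the base to disturb.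

Step 14
Reactants: 23 O-[(1R,2R,3R,4'R,5R)-4'-isobutyl-6,6,6',6',8',8'-hexamethyl-5',7'-dioxo-3',4',5',6',7',8'-hexahydrospiro[bicyclo[3.1.1]heptane-2,2'-chromen]-3-yl] S-methyl dithiocarbonate
Product: 24 (1R,2R,4'R,5S)-4'-isobutyl-6,6,6',6',8',8'-hexamethyl-3',4'-dihydrospiro[bicyclo[3.1.1]heptane-2,2'-chromene]-5',7'(6'H,8'H)-dione
Conditions: Bu3SnH (3 equiv, 0.3 M), Et3B (cat.), air, toluene, rt
Reagents that add atoms: none
Why: Barton–McCombie radical deoxygenation, in which the secondary C3 radical is not cyclobutylcarbinyl (the cyclobutane is two bonds away) and should be trapped by the stannane at room temperature before β-scission of the spiro C–O bond, giving the target with all four stereocentres unchanged.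

**Compound list**

1 | 4-methylpent-3-enoic acid | CC(C)=CCC(=O)O | starting material
2 | 1-(4-methylpent-3-enoyl)imidazole | CC(C)=CCC(=O)n1ccnc1 | intermediate
3 | N-methoxy-N,4-dimethylpent-3-enamide | CC(C)=CCC(=O)N(C)OC | intermediate
4 | vinylmagnesium bromide | C=C[Mg]Br | starting material
5 | 6-methylhepta-1,5-dien-3-one | CC(C)=CCC(=O)C=C | intermediate
6 | rac-5,5-dimethylbicyclo[2.1.1]hexan-2-one | O=C1CC2CC1C2(C)C | intermediate
7 | (S)-N,S-dimethyl-S-phenylsulfoximine | CN=[S@@](C)(=O)c1ccccc1 | starting material
8 | (S)-S-{[(1R,2R,4R)-2-hydroxy-5,5-dimethylbicyclo[2.1.1]hexan-2-yl]methyl}-N-methyl-S-phenylsulfoximine | CN=[S@@](C[C@@]1(O)C[C@H]2C[C@@H]1C2(C)C)(=O)c1ccccc1 | intermediate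
9 | (1R,4R)-5,5-dimethylbicyclo[2.1.1]hexan-2-one | O=C1C[C@H]2C[C@@H]1C2(C)C | intermediate
10 | methoxyallene (1-methoxypropa-1,2-diene) | COC=C=C | starting material
11 | (1R,2R,4R)-2-(1-methoxypropa-1,2-dienyl)-5,5-dimethylbicyclo[2.1.1]hexan-2-ol | COC(=C=C)[C@@]1(O)C[C@H]2C[C@@H]1C2(C)C | intermediate
12 | 1-[(1R,2R,4R)-2-hydroxy-5,5-dimethylbicyclo[2.1.1]hexan-2-yl]prop-2-en-1-one | C=CC(=O)[C@@]1(O)C[C@H]2C[C@@H]1C2(C)C | intermediate
13 | 4-methylpent-1-ene | C=CCC(C)C | starting material
14 | (E)-1-[(1R,2R,4R)-2-hydroxy-5,5-dimethylbicyclo[2.1.1]hexan-2-yl]-5-methylhex-2-en-1-one | CC(C)C/C=C/C(=O)[C@@]1(O)C[C@H]2C[C@@H]1C2(C)C | intermediate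
15 | 2',4',6'-trihydroxyacetophenone | CC(=O)c1c(O)cc(O)cc1O | starting material
16 | 2-acetyl-3-hydroxy-4,4,6,6-tetramethylcyclohex-2-ene-1,5-dione (acetylsyncarpic acid) | CC(=O)C1=C(O)C(C)(C)C(=O)C(C)(C)C1=O | intermediate
17 | syncarpic acid (5-hydroxy-2,2,6,6-tetramethylcyclohex-4-ene-1,3-dione) | CC1(C)C(=O)C=C(O)C(C)(C)C1=O | intermediate
18 | 5-hydroxy-4-{(3R)-1-[(1R,2R,4R)-2-hydroxy-5,5-dimethylbicyclo[2.1.1]hexan-2-yl]-5-methyl-1-oxohexan-3-yl}-2,2,6,6-tetramethylcyclohex-4-ene-1,3-dione (open-chain Michael adduct) | CC(C)C[C@H](CC(=O)[C@@]1(O)C[C@H]2C[C@@H]1C2(C)C)C1=C(O)C(C)(C)C(=O)C(C)(C)C1=O | intermediate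
19 | (4R)-2-hydroxy-2-[(1R,2R,4R)-2-hydroxy-5,5-dimethylbicyclo[2.1.1]hexan-2-yl]-4-isobutyl-6,6,8,8-tetramethyl-3,4-dihydro-2H-chromene-5,7(6H,8H)-dione (cyclic hemiketal, both anomers) | CC(C)C[C@@H]1CC(O)([C@@]2(O)C[C@H]3C[C@@H]2C3(C)C)OC2=C1C(=O)C(C)(C)C(=O)C2(C)C | intermediate
20 | (4R)-2-[(1R,2R,4R)-2-hydroxy-5,5-dimethylbicyclo[2.1.1]hexan-2-yl]-4-isobutyl-6,6,8,8-tetramethyl-5,7-dioxo-3,4,5,6,7,8-hexahydrochromenylium (oxocarbenium ion, triflimide counter-ion) | CC(C)C[C@@H]1CC([C@@]2(O)C[C@H]3C[C@@H]2C3(C)C)=[O+]C2=C1C(=O)C(C)(C)C(=O)C2(C)C | intermediate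
21 | (1R,2R,4'R,5R)-4'-isobutyl-6,6,6',6',8',8'-hexamethyl-3',4'-dihydrospiro[bicyclo[3.1.1]heptane-2,2'-chromene]-3,5',7'(6'H,8'H)-trione | CC(C)C[C@@H]1C[C@@]2(C(=O)C[C@H]3C[C@@H]2C3(C)C)OC2=C1C(=O)C(C)(C)C(=O)C2(C)C | intermediate
22 | (1R,2R,3R,4'R,5R)-3-hydroxy-4'-isobutyl-6,6,6',6',8',8'-hexamethyl-3',4'-dihydrospiro[bicyclo[3.1.1]heptane-2,2'-chromene]-5',7'(6'H,8'H)-dione | CC(C)C[C@@H]1C[C@@]2([C@H](O)C[C@H]3C[C@@H]2C3(C)C)OC2=C1C(=O)C(C)(C)C(=O)C2(C)C | intermediate
23 | O-[(1R,2R,3R,4'R,5R)-4'-isobutyl-6,6,6',6',8',8'-hexamethyl-5',7'-dioxo-3',4',5',6',7',8'-hexahydrospiro[bicyclo[3.1.1]heptane-2,2'-chromen]-3-yl] S-methyl dithiocarbonate | CC(C)C[C@@H]1C[C@@]2([C@H](OC(=S)SC)C[C@H]3C[C@@H]2C3(C)C)OC2=C1C(=O)C(C)(C)C(=O)C2(C)C | intermediate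
24 | (1R,2R,4'R,5S)-4'-isobutyl-6,6,6',6',8',8'-hexamethyl-3',4'-dihydrospiro[bicyclo[3.1.1]heptane-2,2'-chromene]-5',7'(6'H,8'H)-dione | CC(C)C[C@@H]1C[C@@]2(CC[C@H]3C[C@@H]2C3(C)C)OC2=C1C(=O)C(C)(C)C(=O)C2(C)C | target

**Step count and risks**

Total step count: 14. Longest linear sequence: 12 steps (steps 1–7, then 10–14); steps 8–9 form the short second branch.

Steps most likely to fail:

Step 11 (key step). The ring methylene may migrate in place of the bridgehead, which would give the regioisomeric spiro ketone. The bridgehead may add to the other face of the oxocarbenium ion, which would invert the spiro centre. The shift may also run through the open protonated ketone. Fallback with known chemistry, in which the ring expansion is moved to the ketone stage: 9 is homologated with trimethylsilyldiazomethane and BF3·OEt2 (Lewis-acid-promoted diazoalkane ring expansion with migration of the methylene carbon, then protodesilylation on work-up) to (1R,5S)-nopinone F1. Wittig methylenation with Ph3P=CH2 gives (−)-β-pinene F2. The domino Knoevenagel/hetero-Diels–Alder reaction of 17, 3-methylbutanal and F2 proceeds through 2,2,4,4-tetramethyl-6-(3-methylbutylidene)cyclohexane-1,3,5-trione F3 formed in the flask; the heterodiene adds to the alkene face anti to the gem-dimethyl bridge and gives 24 directly, from which the C4' epimer would have to be separated. This fallback sets out from 9 and 17 and comes back to the route at 24.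

Step 10. Facial selectivity at the β-carbon may be poor if ligand and substrate control do not cooperate. Addition to the hindered β-alkyl enone may be sluggish. The Lewis acid may induce an early α-ketol shift of the chelated enone. Fallback that replaces the conjugate addition by a cycloaddition: (1-ethoxyvinyl)lithium is added to 9 (same facial sense as in step 6) to give (1R,2R,4R)-2-(1-ethoxyethenyl)-5,5-dimethylbicyclo[2.1.1]hexan-2-ol F4. This enol ether is combined with 17 and 3-methylbutanal in a domino Knoevenagel/inverse-demand hetero-Diels–Alder reaction (through the enetrione F3 of the first fallback) to give the 2-ethoxy ketal F5. Under the conditions of step 11, F5 loses ethanol to give 20 and then 21. C4' is then under substrate control and its epimers are separated at 21. This fallback sets out from 9 and 17 and comes back to the route at 21.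

Step 14. β-Scission of the spiro C–O bond from the C3 radical, which would open the pyran ring, may compete with hydrogen transfer. Fallback without a radical chain: 22 is dehydrated with the Burgess reagent (syn-elimination; only C4 carries hydrogen, so the double bond can form only away from the spiro centre) to the alkene (1R,2S,4'R,5R)-4'-isobutyl-6,6,6',6',8',8'-hexamethyl-3',4'-dihydrospiro[bicyclo[3.1.1]hept-3-ene-2,2'-chromene]-5',7'(6'H,8'H)-dione F6. F6 is reduced with diimide (KO2C–N=N–CO2K, AcOH), which should leave the allylic C–O bond and the enedione untouched, to give 24. This fallback sets out from 22 and comes back to the route at 24.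

Further compounds
F1 | step 11 | (1R,5S)-6,6-dimethylbicyclo[3.1.1]heptan-2-one (nopinone) | O=C1CC[C@H]2C[C@@H]1C2(C)C
F2 | step 11 | (1S,5S)-6,6-dimethyl-2-methylidenebicyclo[3.1.1]heptane ((−)-β-pinene) | C=C1CC[C@H]2C[C@@H]1C2(C)C
F3 | step 11 | 2,2,4,4-tetramethyl-6-(3-methylbutylidene)cyclohexane-1,3,5-trione | CC(C)CC=C1C(=O)C(C)(C)C(=O)C(C)(C)C1=O
F4 | step 10 | (1R,2R,4R)-2-(1-ethoxyethenyl)-5,5-dimethylbicyclo[2.1.1]hexan-2-ol | C=C(OCC)[C@@]1(O)C[C@H]2C[C@@H]1C2(C)C
F5 | step 10 | (4R)-2-ethoxy-2-[(1R,2R,4R)-2-hydroxy-5,5-dimethylbicyclo[2.1.1]hexan-2-yl]-4-isobutyl-6,6,8,8-tetramethyl-3,4-dihydro-2H-chromene-5,7(6H,8H)-dione | CC(C)C[C@@H]1CC(OCC)([C@@]2(O)C[C@H]3C[C@@H]2C3(C)C)OC2=C1C(=O)C(C)(C)C(=O)C2(C)C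
F6 | step 14 | (1R,2S,4'R,5R)-4'-isobutyl-6,6,6',6',8',8'-hexamethyl-3',4'-dihydrospiro[bicyclo[3.1.1]hept-3-ene-2,2'-chromene]-5',7'(6'H,8'H)-dione | CC(C)C[C@@H]1C[C@@]2(C=C[C@H]3C[C@@H]2C3(C)C)OC2=C1C(=O)C(C)(C)C(=O)C2(C)C
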